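Ring B (C4a, C5, C6, C7, C8, C8a) is read as an aldol and vinylogous-acylation adduct: the C8 hydroxyl is β to the C6 ketone across the fully substituted C7, and C5=C4a is an enone bond ending at the pyran carbon para to O2. One flask therefore joins acetoin (C5–C6–C7) to a side-chain-bearing 4-methoxy-2-pyranone-3-carbaldehyde (C4a–C8a–C8) in a [3+3] annulation: a zinc-catalysed asymmetric direct aldol forms C7–C8 with both stereocentres, then silyl-triflate-driven attack of the acetyl enol silane on the vinylogous ester carbon forms C5–C4a. The lactone carbonyl at C1 is reduced and transposed afterwards; C5 is chlorinated on the way.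

Key step: step 8

Remark: core atoms are numbered as in the isochromene skeleton of the target (C1, O2, C3, C4, C4a, C5–C8, C8a); side-chain atoms carry primes.
Remark: ProPhenol is 2,6-bis{[2-(hydroxydiphenylmethyl)pyrrolidin-1-yl]methyl}-4-methylphenol; the enantiomer that delivers the 7R,8S sense would be chosen by trial.
Remark: compounds 1, 7 and 12 are commercial; 12 is used as the racemate because its stereocentre is lost on enolisation.

Step 1
Reactants: 1 (2S,3S)-2-hydroxy-3-methylpentanoic acid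
Product: 2 (2S,3S)-2-hydroxy-N-methoxy-N,3-dimethylpentanamide
Conditions: MeNHOMe·HCl, EDC·HCl, HOBt, N-methylmorpholine, CH2Cl2, 0 → 23 °C
Reagents that add atoms: N,O-dimethylhydroxylamine hydrochloride, CNOC.Cl
Why: Carbodiimide amide coupling gives the Weinreb amide without touching the two stereocentres, which come from the chiral pool and become C4′ and C5′.

Step 2
Reactants: 2 (2S,3S)-2-hydroxy-N-methoxy-N,3-dimethylpentanamide
Product: 3 (4S,5S)-4-hydroxy-5-methylhept-1-en-3-one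
Conditions: CH2=CHMgBr (3 equiv), THF, −78 → 0 °C; cold aq. NH4Cl
Reagents that add atoms: vinylmagnesium bromide, C=C[Mg]Br
Why: Weinreb ketone synthesis, in which the first equivalent of Grignard reagent deprotonates the hydroxyl and the chelated tetrahedral adduct collapses only on work-up, so the vinyl ketone should form without over-addition or epimerisation.

Step 3
Reactants: 3 (4S,5S)-4-hydroxy-5-methylhept-1-en-3-one
Product: 4 (3R,4S,5S)-3,5-dimethylhept-1-ene-3,4-diol
Conditions: MeMgBr (3 equiv), THF, −78 °C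
Reagents that add atoms: methylmagnesium bromide, C[Mg]Br
Why: Chelation-controlled Grignard 1,2-addition, in which the magnesium alkoxide and the carbonyl oxygen form a five-membered chelate and methyl adds to the face anti to the sec-butyl group, which should set C3 as R.

Step 4
Reactants: 4 (3R,4S,5S)-3,5-dimethylhept-1-ene-3,4-diol
Product: 5 (3R,4S,5S)-3,5-dimethyl-3,4-bis(triethylsilyloxy)hept-1-ene
Conditions: Et3SiOTf, 2,6-lutidine, CH2Cl2, −78 → 0 °C
Reagents that add atoms: triethylsilyl trifluoromethanesulfonate, CC[Si](CC)(CC)OS(=O)(=O)C(F)(F)F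
Why: Silylation with the silyl triflate protects both the secondary and the hindered tertiary hydroxyl as triethylsilyl ethers.

Step 5
Reactants: 5 (3R,4S,5S)-3,5-dimethyl-3,4-bis(triethylsilyloxy)hept-1-ene
Product: 6 (2S,3S,4S)-2,4-dimethyl-2,3-bis(triethylsilyloxy)hexanal
Conditions: O3, CH2Cl2, −78 °C; then PPh3
Reagents that add atoms: ozone, [O-][O+]=O
Why: Ozonolysis with reductive work-up cleaves the terminal vinyl group to an α-silyloxy aldehyde that has no α-hydrogen and so cannot epimerise.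

Step 6
Reactants: 7 4-methoxy-6-methyl-2H-pyran-2-one; 6 (2S,3S,4S)-2,4-dimethyl-2,3-bis(triethylsilyloxy)hexanal
Product: 10 6-[(1E,3R,4S,5S)-3,5-dimethyl-3,4-bis(triethylsilyloxy)hept-1-en-1-yl]-4-methoxy-2H-pyran-2-one, via lithium aldolate 8 (not isolated), via secondary mesylate 9 (not isolated)
Conditions: LiN(i-Pr)2, THF, −78 °C; 6; then MsCl, −78 → 0 °C; then DBU, 23 °C
Reagents that add atoms: none
Why: Vinylogous aldol addition of the 6-methyl anion of the pyranone to the aldehyde, mesylation of the aldolate and E1cB elimination (aldol condensation) should give the conjugated alkene in the favoured E geometry anti to the quaternary carbon.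

Step 7
Reactants: 10 6-[(1E,3R,4S,5S)-3,5-dimethyl-3,4-bis(triethylsilyloxy)hept-1-en-1-yl]-4-methoxy-2H-pyran-2-one
Product: 11 6-[(1E,3R,4S,5S)-3,5-dimethyl-3,4-bis(triethylsilyloxy)hept-1-en-1-yl]-4-methoxy-2-oxo-2H-pyran-3-carbaldehyde
Conditions: lithium 2,2,6,6-tetramethylpiperidide, THF, −78 °C; DMF; aq. NH4Cl
Reagents that add atoms: N,N-dimethylformamide, CN(C)C=O
Why: Directed lithiation at C3 of the pyranone, the ring position flanked by the lactone carbonyl and the methoxy group, followed by formylation with DMF installs the aldehyde carbon that becomes C8.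

Step 8
Reactants: 11 6-[(1E,3R,4S,5S)-3,5-dimethyl-3,4-bis(triethylsilyloxy)hept-1-en-1-yl]-4-methoxy-2-oxo-2H-pyran-3-carbaldehyde; 12 3-hydroxybutan-2-one (acetoin)
Product: 15 (7R,8S)-3-[(1E,3R,4S,5S)-3,5-dimethyl-3,4-bis(triethylsilyloxy)hept-1-en-1-yl]-7-methyl-7,8-bis(triethylsilyloxy)-7,8-dihydro-1H-isochromene-1,6(5H)-dione, via aldol adduct 13 (not isolated), via tris(silyl) enol ether 14 (not isolated)
Conditions: Et2Zn (20 mol %), ProPhenol (10 mol %, enantiomer chosen for the 7R,8S configuration), THF, −20 °C; then CH2Cl2, i-Pr2NEt, Et3SiOTf, −78 → 0 °C; aq. NaHCO3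
Reagents that add atoms: triethylsilyl trifluoromethanesulfonate, CC[Si](CC)(CC)OS(=O)(=O)C(F)(F)F
Why: Proposed new method: The dinuclear zinc alkoxide catalyst should convert acetoin into a chelated Z-zinc enediolate that adds through its carbinol carbon (C7) to the zinc-bound aldehyde carbon (C8) in a closed transition state, giving 13. Et3SiOTf with i-Pr2NEt should then cap both alkoxides, turn the only enolisable position left, the acetyl methyl (C5), into enol silane 14, and O-silylate the lactone to a 2-silyloxy-4-methoxypyrylium ion whose C4a is attacked by C5 with loss of MeOSiEt3. The closest known reactions are the zinc-catalysed direct aldol of α-hydroxy ketones to syn-diols (also with tetrasubstituted carbinol carbons), the ipso-substitution of 4-alkoxypyrylium salts by carbon nucleophiles, and the [3+3] cyclisation of 4-chloro-3-formylcoumarin with 1,3-dinucleophiles. Ring B closes by a 6-(enolendo)-endo-trig addition–elimination at C4a. C7 (R) and C8 (S) are both set in the aldol by the ligand: the chelated enediolate places the C7 oxygen syn to the new C8 hydroxyl, which is the trans diol of the ring, and the ligand selects the aldehyde face. The step needs enolisation of acetoin at the hydroxylated carbon, which chelation of its hydroxyl to zinc should secure, and bond formation at C4a and not at C1, which is secured because C4a carries the methoxy leaving group whereas C1 is a lactone carbonyl to which addition is reversible.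

Step 9
Reactants: 15 (7R,8S)-3-[(1E,3R,4S,5S)-3,5-dimethyl-3,4-bis(triethylsilyloxy)hept-1-en-1-yl]-7-methyl-7,8-bis(triethylsilyloxy)-7,8-dihydro-1H-isochromene-1,6(5H)-dione
Product: 16 (7R,8S)-5-chloro-3-[(1E,3R,4S,5S)-3,5-dimethyl-3,4-bis(triethylsilyloxy)hept-1-en-1-yl]-7-methyl-7,8-bis(triethylsilyloxy)-7,8-dihydro-1H-isochromene-1,6(5H)-dione
Conditions: N-chlorosuccinimide (1.05 equiv), CH2Cl2, 0 °C
Reagents that add atoms: N-chlorosuccinimide, O=C1CCC(=O)N1Cl
Why: Electrophilic α-chlorination of the vinylogous β-keto lactone should occur through its enol at C5, the doubly activated methylene, and the C5 configuration is irrelevant because this carbon becomes sp2.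

Step 10
Reactants: 16 (7R,8S)-5-chloro-3-[(1E,3R,4S,5S)-3,5-dimethyl-3,4-bis(triethylsilyloxy)hept-1-en-1-yl]-7-methyl-7,8-bis(triethylsilyloxy)-7,8-dihydro-1H-isochromene-1,6(5H)-dione
Product: 19 (7R,8S)-5-chloro-3-[(1E,3R,4S,5S)-3,5-dimethyl-3,4-bis(triethylsilyloxy)hept-1-en-1-yl]-7-methyl-7,8-bis(triethylsilyloxy)-7,8-dihydro-6H-isochromen-6-one, via silyl dienol ether 17 (not isolated), via lactol 18 (not isolated)
Conditions: Et3SiOTf, Et3N, CH2Cl2, −78 °C; i-Bu2AlH (1.2 equiv), −78 °C; aq. potassium sodium tartrate; then pyridinium p-toluenesulfonate, wet THF, 0 °C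
Reagents that add atoms: none
Why: Stork–Danheiser-type reduction and transposition, in which the ketone is masked as silyl dienol ether 17, the lactone is reduced to lactol 18, and mild acid ionises the lactol to a pyrylium ion that loses the silyl group to leave the 4-ylidene pyran with C4a=C5 and C8a=C1 in place.

Step 11
Reactants: 19 (7R,8S)-5-chloro-3-[(1E,3R,4S,5S)-3,5-dimethyl-3,4-bis(triethylsilyloxy)hept-1-en-1-yl]-7-methyl-7,8-bis(triethylsilyloxy)-7,8-dihydro-6H-isochromen-6-one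
Product: 20 (7R,8S)-5-chloro-3-[(1E,3R,4S,5S)-3,4-dihydroxy-3,5-dimethylhept-1-en-1-yl]-7,8-dihydroxy-7-methyl-7,8-dihydro-6H-isochromen-6-one
Conditions: HF·pyridine, pyridine, THF, 0 → 23 °C
Reagents that add atoms: none
Why: Fluoride-mediated desilylation with buffered HF·pyridine should remove all four triethylsilyl ethers without ionising the C8 or C3′ carbinols.

Compound list
1 | (2S,3S)-2-hydroxy-3-methylpentanoic acid | CC[C@H](C)[C@H](O)C(=O)O | starting material
2 | (2S,3S)-2-hydroxy-N-methoxy-N,3-dimethylpentanamide | CC[C@H](C)[C@H](O)C(=O)N(C)OC | intermediate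
3 | (4S,5S)-4-hydroxy-5-methylhept-1-en-3-one | CC[C@H](C)[C@H](O)C(=O)C=C | intermediate
4 | (3R,4S,5S)-3,5-dimethylhept-1-ene-3,4-diol | CC[C@H](C)[C@H](O)[C@](C)(O)C=C | intermediate
5 | (3R,4S,5S)-3,5-dimethyl-3,4-bis(triethylsilyloxy)hept-1-ene | CC[C@H](C)[C@H](O[Si](CC)(CC)CC)[C@](C)(O[Si](CC)(CC)CC)C=C | intermediate
6 | (2S,3S,4S)-2,4-dimethyl-2,3-bis(triethylsilyloxy)hexanal | CC[C@H](C)[C@H](O[Si](CC)(CC)CC)[C@](C)(O[Si](CC)(CC)CC)C=O | intermediate
7 | 4-methoxy-6-methyl-2H-pyran-2-one | COC1=CC(=O)OC(C)=C1 | starting material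
8 | 6-[2-hydroxy-3,5-dimethyl-3,4-bis(triethylsilyloxy)heptyl]-4-methoxy-2H-pyran-2-one, lithium alkoxide, both C2′ epimers, C3′ to C5′ as in 6 | CC[C@H](C)[C@H](O[Si](CC)(CC)CC)[C@](C)(O[Si](CC)(CC)CC)C(O)CC1=CC(OC)=CC(=O)O1 | intermediate
9 | 6-[3,5-dimethyl-2-(methylsulfonyloxy)-3,4-bis(triethylsilyloxy)heptyl]-4-methoxy-2H-pyran-2-one, both C2′ epimers, C3′ to C5′ as in 6 | CC[C@H](C)[C@H](O[Si](CC)(CC)CC)[C@](C)(O[Si](CC)(CC)CC)C(OS(C)(=O)=O)CC1=CC(OC)=CC(=O)O1 | intermediate
10 | 6-[(1E,3R,4S,5S)-3,5-dimethyl-3,4-bis(triethylsilyloxy)hept-1-en-1-yl]-4-methoxy-2H-pyran-2-one | CC[C@H](C)[C@H](O[Si](CC)(CC)CC)[C@](C)(O[Si](CC)(CC)CC)/C=C/C1=CC(OC)=CC(=O)O1 | intermediate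
11 | 6-[(1E,3R,4S,5S)-3,5-dimethyl-3,4-bis(triethylsilyloxy)hept-1-en-1-yl]-4-methoxy-2-oxo-2H-pyran-3-carbaldehyde | CC[C@H](C)[C@H](O[Si](CC)(CC)CC)[C@](C)(O[Si](CC)(CC)CC)/C=C/C1=CC(OC)=C(C=O)C(=O)O1 | intermediate
12 | 3-hydroxybutan-2-one (acetoin, racemic) | CC(O)C(C)=O | starting material
13 | 6-[(1E,3R,4S,5S)-3,5-dimethyl-3,4-bis(triethylsilyloxy)hept-1-en-1-yl]-3-[(1S,2R)-1,2-dihydroxy-2-methyl-3-oxobutyl]-4-methoxy-2H-pyran-2-one, as zinc alkoxide | CC[C@H](C)[C@H](O[Si](CC)(CC)CC)[C@](C)(O[Si](CC)(CC)CC)/C=C/C1=CC(OC)=C(C(=O)O1)[C@H](O)[C@@](C)(O)C(C)=O | intermediate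
14 | 6-[(1E,3R,4S,5S)-3,5-dimethyl-3,4-bis(triethylsilyloxy)hept-1-en-1-yl]-4-methoxy-3-[(1S,2R)-2-methyl-1,2,3-tris(triethylsilyloxy)but-3-en-1-yl]-2H-pyran-2-one | CC[C@H](C)[C@H](O[Si](CC)(CC)CC)[C@](C)(O[Si](CC)(CC)CC)/C=C/C1=CC(OC)=C(C(=O)O1)[C@H](O[Si](CC)(CC)CC)[C@@](C)(O[Si](CC)(CC)CC)C(=C)O[Si](CC)(CC)CC | intermediate
15 | (7R,8S)-3-[(1E,3R,4S,5S)-3,5-dimethyl-3,4-bis(triethylsilyloxy)hept-1-en-1-yl]-7-methyl-7,8-bis(triethylsilyloxy)-7,8-dihydro-1H-isochromene-1,6(5H)-dione | CC[C@H](C)[C@H](O[Si](CC)(CC)CC)[C@](C)(O[Si](CC)(CC)CC)/C=C/C1=CC2=C(C(=O)O1)[C@H](O[Si](CC)(CC)CC)[C@@](C)(O[Si](CC)(CC)CC)C(=O)C2 | intermediate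
16 | (7R,8S)-5-chloro-3-[(1E,3R,4S,5S)-3,5-dimethyl-3,4-bis(triethylsilyloxy)hept-1-en-1-yl]-7-methyl-7,8-bis(triethylsilyloxy)-7,8-dihydro-1H-isochromene-1,6(5H)-dione, C5 epimers in equilibrium with the enol | CC[C@H](C)[C@H](O[Si](CC)(CC)CC)[C@](C)(O[Si](CC)(CC)CC)/C=C/C1=CC2=C(C(=O)O1)[C@H](O[Si](CC)(CC)CC)[C@@](C)(O[Si](CC)(CC)CC)C(=O)C2Cl | intermediate
17 | (7R,8S)-5-chloro-3-[(1E,3R,4S,5S)-3,5-dimethyl-3,4-bis(triethylsilyloxy)hept-1-en-1-yl]-7-methyl-6,7,8-tris(triethylsilyloxy)-7,8-dihydro-1H-isochromen-1-one | CC[C@H](C)[C@H](O[Si](CC)(CC)CC)[C@](C)(O[Si](CC)(CC)CC)/C=C/C1=CC2=C(C(=O)O1)[C@H](O[Si](CC)(CC)CC)[C@@](C)(O[Si](CC)(CC)CC)C(O[Si](CC)(CC)CC)=C2Cl | intermediate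
18 | (7R,8S)-5-chloro-3-[(1E,3R,4S,5S)-3,5-dimethyl-3,4-bis(triethylsilyloxy)hept-1-en-1-yl]-7-methyl-6,7,8-tris(triethylsilyloxy)-7,8-dihydro-1H-isochromen-1-ol, both C1 epimers | CC[C@H](C)[C@H](O[Si](CC)(CC)CC)[C@](C)(O[Si](CC)(CC)CC)/C=C/C1=CC2=C(C(O)O1)[C@H](O[Si](CC)(CC)CC)[C@@](C)(O[Si](CC)(CC)CC)C(O[Si](CC)(CC)CC)=C2Cl | intermediate
19 | (7R,8S)-5-chloro-3-[(1E,3R,4S,5S)-3,5-dimethyl-3,4-bis(triethylsilyloxy)hept-1-en-1-yl]-7-methyl-7,8-bis(triethylsilyloxy)-7,8-dihydro-6H-isochromen-6-one | CC[C@H](C)[C@H](O[Si](CC)(CC)CC)[C@](C)(O[Si](CC)(CC)CC)/C=C/C1=CC2=C(Cl)C(=O)[C@](C)(O[Si](CC)(CC)CC)[C@@H](O[Si](CC)(CC)CC)C2=CO1 | intermediate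
20 | (7R,8S)-5-chloro-3-[(1E,3R,4S,5S)-3,4-dihydroxy-3,5-dimethylhept-1-en-1-yl]-7,8-dihydroxy-7-methyl-7,8-dihydro-6H-isochromen-6-one (CNP0133971.5) | CC[C@H](C)[C@H](O)[C@](C)(O)/C=C/C1=CC2=C(Cl)C(=O)[C@](C)(O)[C@@H](O)C2=CO1 | target

Total steps: 11. Longest linear sequence: 11 steps (1 to 20); 7 and 12 are bought and enter at steps 6 and 8.

Steps most likely to fail

Step 8. In the zinc stage, enolisation may take place at the acetyl methyl instead of the carbinol carbon, a zinc alkoxide may displace the methoxy group at C4a or open the lactone, and facial selectivity with an aliphatic hydroxy ketone may be poor. In the silyl stage, the C8 silyloxy group may ionise before ring closure. The fallback uses known chemistry, sets out from 11 and comes back to the route at 15. Butane-2,3-dione would be reductively silylated with Mg and Et3SiCl in THF to the enediol bis(silyl ether) (Z)-2,3-bis(triethylsilyloxy)but-2-ene F1. A Mukaiyama aldol addition of this preformed, symmetrical enol silane to 11 would be run under Cu(OTf)2 and 2,2′-(propane-2,2-diyl)bis(4-tert-butyl-4,5-dihydrooxazole), whichever enantiomer leads to the 7R,8S series, in CH2Cl2 at −78 °C, where the aldehyde and lactone carbonyl oxygens chelate copper. After silyl transfer it should give 6-[(1E,3R,4S,5S)-3,5-dimethyl-3,4-bis(triethylsilyloxy)hept-1-en-1-yl]-4-methoxy-3-[(1S,2R)-2-methyl-3-oxo-1,2-bis(triethylsilyloxy)butyl]-2H-pyran-2-one F2. Adding i-Pr2NEt and Et3SiOTf to the same flask would convert it into 14 and on to 15 as in step 8. Isomers at C7 and C8 that remain would be removed by chromatography at 15.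

Step 10. The open hydroxy aldehyde form of the lactol may be reduced further, silylation may occur at the lactone oxygen instead of O6, or the C8 silyloxy group may be lost by vinylogous elimination from the silyl dienol ether. The fallback sets out from 16 and comes back at 19 by deliberate exhaustive reduction and re-oxidation. Compound 16 would be silylated to 17 as in step 10 and reduced with excess i-Bu2AlH (3 equiv, −78 → −20 °C). The lactol opens, its aldehyde is reduced while the C3 ketone is held as the aluminium enolate, and work-up should give (3E,5R,6S,7S)-1-[(3S,4R)-6-chloro-2-(hydroxymethyl)-4-methyl-3,4,5-tris(triethylsilyloxy)cyclohexa-1,5-dien-1-yl]-5,7-dimethyl-5,6-bis(triethylsilyloxy)non-3-en-2-one F3. MnO2 in CH2Cl2 would oxidise the allylic primary alcohol to (3E,5R,6S,7S)-1-[(3S,4R)-6-chloro-2-formyl-4-methyl-3,4,5-tris(triethylsilyloxy)cyclohexa-1,5-dien-1-yl]-5,7-dimethyl-5,6-bis(triethylsilyloxy)non-3-en-2-one F4. Pyridinium p-toluenesulfonate in wet THF would then cyclise the enol oxygen of the C3 ketone onto the aldehyde, giving the pyrylium ion, which loses the silyl group to give 19.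

Step 7. The amide base may deprotonate C5 of the pyranone or add to C6 instead of lithiating C3. The fallback sets out from 10 and comes back at 11 by electrophilic halogenation and halogen–metal exchange. N-Bromosuccinimide in MeCN at 0 °C should brominate C3, the most nucleophilic ring carbon of the 4-methoxy-2-pyranone, to give 3-bromo-6-[(1E,3R,4S,5S)-3,5-dimethyl-3,4-bis(triethylsilyloxy)hept-1-en-1-yl]-4-methoxy-2H-pyran-2-one F5. Bromine–magnesium exchange with i-PrMgCl·LiCl in THF at −40 °C and quenching with DMF would then give 11.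

Further compounds
F1 | step 8 | (Z)-2,3-bis(triethylsilyloxy)but-2-ene | C/C(O[Si](CC)(CC)CC)=C(\C)O[Si](CC)(CC)CC
F2 | step 8 | 6-[(1E,3R,4S,5S)-3,5-dimethyl-3,4-bis(triethylsilyloxy)hept-1-en-1-yl]-4-methoxy-3-[(1S,2R)-2-methyl-3-oxo-1,2-bis(triethylsilyloxy)butyl]-2H-pyran-2-one | CC[C@H](C)[C@H](O[Si](CC)(CC)CC)[C@](C)(O[Si](CC)(CC)CC)/C=C/C1=CC(OC)=C(C(=O)O1)[C@H](O[Si](CC)(CC)CC)[C@@](C)(O[Si](CC)(CC)CC)C(C)=O
F3 | step 10 | (3E,5R,6S,7S)-1-[(3S,4R)-6-chloro-2-(hydroxymethyl)-4-methyl-3,4,5-tris(triethylsilyloxy)cyclohexa-1,5-dien-1-yl]-5,7-dimethyl-5,6-bis(triethylsilyloxy)non-3-en-2-one | CC[C@H](C)[C@H](O[Si](CC)(CC)CC)[C@](C)(O[Si](CC)(CC)CC)/C=C/C(=O)CC1=C(CO)[C@H](O[Si](CC)(CC)CC)[C@@](C)(O[Si](CC)(CC)CC)C(O[Si](CC)(CC)CC)=C1Cl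
F4 | step 10 | (3E,5R,6S,7S)-1-[(3S,4R)-6-chloro-2-formyl-4-methyl-3,4,5-tris(triethylsilyloxy)cyclohexa-1,5-dien-1-yl]-5,7-dimethyl-5,6-bis(triethylsilyloxy)non-3-en-2-one | CC[C@H](C)[C@H](O[Si](CC)(CC)CC)[C@](C)(O[Si](CC)(CC)CC)/C=C/C(=O)CC1=C(C=O)[C@H](O[Si](CC)(CC)CC)[C@@](C)(O[Si](CC)(CC)CC)C(O[Si](CC)(CC)CC)=C1Cl
F5 | step 7 | 3-bromo-6-[(1E,3R,4S,5S)-3,5-dimethyl-3,4-bis(triethylsilyloxy)hept-1-en-1-yl]-4-methoxy-2H-pyran-2-one | CC[C@H](C)[C@H](O[Si](CC)(CC)CC)[C@](C)(O[Si](CC)(CC)CC)/C=C/C1=CC(OC)=C(Br)C(=O)O1
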